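## Retrosynthetic overview

1. Hanultarin is the mono-(E)-ferulate of (8R,8'R)-secoisolariciresinol. The last disconnections are the three phenol O–Si bonds and the ester C–O bond; the protected diol has a twofold axis, so its two CH2OH groups are homotopic and monoacylation can give only one monoester.
2. The diol is unfolded by LiAlH4 from a temporary trans-3,4-dibenzyl-γ-lactone acetal, which is the desulfurized form of the key-step product.
3. Key disconnection: the benzylic CH2–C8 bond, made by alkylating a lactone enolate with a vanillyl bromide. In the same pot the twin ArC–C8' bond is made by 1,4-addition of a lithiated 2-aryl-1,3-dithiane to (5R)-5-(l-menthyloxy)butenolide (three components, two C–C bonds, both stereocentres).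
4. Enabling feature: the 1,4-dioxygenated chain C9–C8–C8'–C9' with trans benzyl groups on adjacent carbons maps onto a five-membered lactone (ring O, C9 as carbonyl, C8, C8', C9' as acetal carbon). There C8' is a Michael β-carbon, C8 the derived enolate carbon, and the C9' acetal centre relays chirality to C8' and then to C8.
5. Ring order: no ring of the target is built (the three arenes come from vanillin and ferulic acid). Only temporary rings are used: the dithiane (made in step 2, cleaved in step 6) and the lactone brought in with the butenolide (opened in step 7).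

Key step: step 5

Remark: butenolide 6 is assumed to be purchasable as the crystalline (5R) epimer derived from l-menthol, where l-menthyl = (1R,2S,5R)-2-isopropyl-5-methylcyclohexyl. Lignan numbering is used for the chain (C7/C7' benzylic, C8/C8' stereocentres, C9/C9' oxygenated carbons).

## Route

Step 1
Reactants: 1 vanillin
Product: 2 3-methoxy-4-[(triisopropylsilyl)oxy]benzaldehyde
Conditions: TIPSCl, imidazole, DMF, rt
Reagents that add atoms: triisopropylsilyl chloride, CC(C)[Si](Cl)(C(C)C)C(C)C
Why: Imidazole-promoted silylation of the phenol; the bulky TIPS ether is chosen because it should survive n-BuLi, Raney Ni and LiAlH4 and leave at the end with fluoride.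

Step 2
Reactants: 2 3-methoxy-4-[(triisopropylsilyl)oxy]benzaldehyde
Product: 3 2-{3-methoxy-4-[(triisopropylsilyl)oxy]phenyl}-1,3-dithiane
Conditions: HS(CH2)3SH, BF3·OEt2 (cat.), CH2Cl2, 0 °C to rt
Reagents that add atoms: propane-1,3-dithiol, SCCCS
Why: Lewis-acid-catalysed thioacetalisation of the aryl aldehyde gives the 2-aryl-1,3-dithiane, a Corey–Seebach carbanion precursor that serves here as a masked benzyl anion; the aryl silyl ether should tolerate catalytic BF3·OEt2 at 0 °C.

Step 3
Reactants: 2 3-methoxy-4-[(triisopropylsilyl)oxy]benzaldehyde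
Product: 4 {3-methoxy-4-[(triisopropylsilyl)oxy]phenyl}methanol
Conditions: NaBH4, THF/EtOH, 0 °C
Reagents that add atoms: none
Why: Borohydride reduction of the aldehyde to the benzylic alcohol, a reaction that leaves aryl silyl ethers intact at 0 °C.

Step 4
Reactants: 4 {3-methoxy-4-[(triisopropylsilyl)oxy]phenyl}methanol
Product: 5 4-(bromomethyl)-2-methoxy-1-[(triisopropylsilyl)oxy]benzene
Conditions: CBr4, PPh3, CH2Cl2, 0 °C
Reagents that add atoms: carbon tetrabromide, BrC(Br)(Br)Br
Why: Appel bromination under neutral conditions converts the benzylic alcohol into the bromide without exposing the ionisable p-silyloxybenzyl system to acid; the bromide is used at once.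

Step 5
Reactants: 3 2-{3-methoxy-4-[(triisopropylsilyl)oxy]phenyl}-1,3-dithiane; 6 (5R)-5-(l-menthyloxy)furan-2(5H)-one; 5 4-(bromomethyl)-2-methoxy-1-[(triisopropylsilyl)oxy]benzene
Product: 9 (3R,4R,5R)-3-{3-methoxy-4-[(triisopropylsilyl)oxy]benzyl}-4-(2-{3-methoxy-4-[(triisopropylsilyl)oxy]phenyl}-1,3-dithian-2-yl)-5-(l-menthyloxy)dihydrofuran-2(3H)-one, via lithiated dithiane 7 (not isolated), via lithium enolate 8 (not isolated)
Conditions: n-BuLi, THF, −78 to −20 °C; then 6, −78 °C; then 5, DMPU, −78 °C to rt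
Reagents that add atoms: none
Why: Deprotonation of 3 gives the soft, sulfur- and aryl-stabilised carbanion 7, which adds in a 1,4-sense to position 4 of butenolide 6 to give lithium enolate 8, and 8 is then C-alkylated at position 3 by benzylic bromide 5 (SN2), which forms the benzylic CH2–C8 bond of the target. The closest known reaction type is the one-pot tandem conjugate addition–enolate alkylation of lithiated 2-aryl-1,3-dithianes with 5-alkoxyfuran-2(5H)-ones and benzylic halides, a three-component entry to dibenzylbutyrolactone lignans. No ring is closed; the lactone ring is brought in with 6 and serves only as a template. C8' (lactone position 4) is set by the acetal stereocentre at position 5, the nucleophile entering anti to the menthyloxy group, and C8 (position 3) is set by the new position-4 substituent, the bromide entering anti to the bulky dithianyl group, so the (5R) auxiliary should give the 3,4-trans product with both new centres R. The step needs 1,4- rather than 1,2-addition, which the delocalised dithianyl anion and the low temperature secure, and C-monoalkylation faster than proton transfer or retro-Michael cleavage, which the reactive benzylic bromide together with DMPU and the single, shielded α-hydrogen left in 9 secure.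

Step 6
Reactants: 9 (3R,4R,5R)-3-{3-methoxy-4-[(triisopropylsilyl)oxy]benzyl}-4-(2-{3-methoxy-4-[(triisopropylsilyl)oxy]phenyl}-1,3-dithian-2-yl)-5-(l-menthyloxy)dihydrofuran-2(3H)-one
Product: 10 (3R,4R,5R)-3,4-bis{3-methoxy-4-[(triisopropylsilyl)oxy]benzyl}-5-(l-menthyloxy)dihydrofuran-2(3H)-one
Conditions: Raney Ni, EtOH/THF, rt to 60 °C
Reagents that add atoms: none
Why: Mozingo-type Raney Ni hydrogenolysis of both benzylic C–S bonds turns the dithioketal carbon into the C7' methylene under neutral conditions that should leave the acetal, the lactone, the silyl ethers and both stereocentres untouched.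

Step 7
Reactants: 10 (3R,4R,5R)-3,4-bis{3-methoxy-4-[(triisopropylsilyl)oxy]benzyl}-5-(l-menthyloxy)dihydrofuran-2(3H)-one
Product: 11 (2R,3R)-2,3-bis{3-methoxy-4-[(triisopropylsilyl)oxy]benzyl}butane-1,4-diol
Conditions: LiAlH4, THF, 0 °C to rt; Rochelle salt work-up
Reagents that add atoms: none
Why: LiAlH4 reduction of the pseudo-ester: hydride addition to the lactone carbonyl, ring opening, loss of menthoxide from the resulting hemiacetal and reduction of both aldehyde-level carbons should give the 1,4-diol with C8 and C8' unchanged and the auxiliary released as menthol.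

Step 8
Reactants: 12 (E)-ferulic acid
Product: 14 (E)-3-{3-methoxy-4-[(triisopropylsilyl)oxy]phenyl}acrylic acid, via bis-silylated ferulate 13 (not isolated)
Conditions: TIPSCl (2.2 equiv), imidazole, DMF, rt; then K2CO3, THF/MeOH/H2O, 0 °C; acidic work-up
Reagents that add atoms: triisopropylsilyl chloride, CC(C)[Si](Cl)(C(C)C)C(C)C
Why: Exhaustive silylation followed by selective hydrolysis of the far more labile silyl ester should leave the phenol-protected acid, with the (E)-alkene untouched.

Step 9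
Reactants: 11 (2R,3R)-2,3-bis{3-methoxy-4-[(triisopropylsilyl)oxy]benzyl}butane-1,4-diol (2 equiv); 14 (E)-3-{3-methoxy-4-[(triisopropylsilyl)oxy]phenyl}acrylic acid
Product: 15 (2R,3R)-4-hydroxy-2,3-bis{3-methoxy-4-[(triisopropylsilyl)oxy]benzyl}butyl (E)-3-{3-methoxy-4-[(triisopropylsilyl)oxy]phenyl}acrylate
Conditions: EDC·HCl, DMAP (cat.), CH2Cl2, 0 °C to rt, slow addition of 14; unreacted 11 recovered
Reagents that add atoms: none
Why: Steglich esterification of a primary alcohol; because the two CH2OH groups of 11 are interchanged by its twofold axis, monoacylation can give only one monoester, and excess diol with slow addition of the acid should limit diester formation.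

Step 10
Reactants: 15 (2R,3R)-4-hydroxy-2,3-bis{3-methoxy-4-[(triisopropylsilyl)oxy]benzyl}butyl (E)-3-{3-methoxy-4-[(triisopropylsilyl)oxy]phenyl}acrylate
Product: 16 hanultarin
Conditions: TBAF, AcOH, THF, 0 °C
Reagents that add atoms: none
Why: Fluoride cleaves the three aryl O–Si bonds (phenoxide leaving groups) under acetic acid buffering that should protect the cinnamate ester, and a 1,4-acyl shift between the two homotopic hydroxyls would be degenerate.

## Compound list

1 | vanillin | COc1cc(C=O)ccc1O | starting material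
2 | 3-methoxy-4-[(triisopropylsilyl)oxy]benzaldehyde | COc1cc(C=O)ccc1O[Si](C(C)C)(C(C)C)C(C)C | intermediate
3 | 2-{3-methoxy-4-[(triisopropylsilyl)oxy]phenyl}-1,3-dithiane | COc1cc(C2SCCCS2)ccc1O[Si](C(C)C)(C(C)C)C(C)C | intermediate
4 | {3-methoxy-4-[(triisopropylsilyl)oxy]phenyl}methanol | COc1cc(CO)ccc1O[Si](C(C)C)(C(C)C)C(C)C | intermediate
5 | 4-(bromomethyl)-2-methoxy-1-[(triisopropylsilyl)oxy]benzene | COc1cc(CBr)ccc1O[Si](C(C)C)(C(C)C)C(C)C | intermediate
6 | (5R)-5-{[(1R,2S,5R)-2-isopropyl-5-methylcyclohexyl]oxy}furan-2(5H)-one | O=C1C=C[C@H](O[C@@H]2C[C@H](C)CC[C@H]2C(C)C)O1 | starting material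
7 | 2-lithio-2-{3-methoxy-4-[(triisopropylsilyl)oxy]phenyl}-1,3-dithiane | [Li]C1(c2ccc(O[Si](C(C)C)(C(C)C)C(C)C)c(OC)c2)SCCCS1 | intermediate (not isolated)
8 | lithium (4R,5R)-4-(2-{3-methoxy-4-[(triisopropylsilyl)oxy]phenyl}-1,3-dithian-2-yl)-5-(l-menthyloxy)-4,5-dihydrofuran-2-olate | [Li]OC1=C[C@@H](C2(c3ccc(O[Si](C(C)C)(C(C)C)C(C)C)c(OC)c3)SCCCS2)[C@H](O[C@@H]2C[C@H](C)CC[C@H]2C(C)C)O1 | intermediate (not isolated)
9 | (3R,4R,5R)-3-{3-methoxy-4-[(triisopropylsilyl)oxy]benzyl}-4-(2-{3-methoxy-4-[(triisopropylsilyl)oxy]phenyl}-1,3-dithian-2-yl)-5-(l-menthyloxy)dihydrofuran-2(3H)-one | O=C1O[C@@H](O[C@@H]2C[C@H](C)CC[C@H]2C(C)C)[C@H](C2(c3ccc(O[Si](C(C)C)(C(C)C)C(C)C)c(OC)c3)SCCCS2)[C@H]1Cc1ccc(O[Si](C(C)C)(C(C)C)C(C)C)c(OC)c1 | intermediate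
10 | (3R,4R,5R)-3,4-bis{3-methoxy-4-[(triisopropylsilyl)oxy]benzyl}-5-(l-menthyloxy)dihydrofuran-2(3H)-one | O=C1O[C@@H](O[C@@H]2C[C@H](C)CC[C@H]2C(C)C)[C@H](Cc2ccc(O[Si](C(C)C)(C(C)C)C(C)C)c(OC)c2)[C@H]1Cc1ccc(O[Si](C(C)C)(C(C)C)C(C)C)c(OC)c1 | intermediate
11 | (2R,3R)-2,3-bis{3-methoxy-4-[(triisopropylsilyl)oxy]benzyl}butane-1,4-diol | OC[C@H](Cc1ccc(O[Si](C(C)C)(C(C)C)C(C)C)c(OC)c1)[C@H](CO)Cc1ccc(O[Si](C(C)C)(C(C)C)C(C)C)c(OC)c1 | intermediate
12 | (E)-ferulic acid | COc1cc(/C=C/C(=O)O)ccc1O | starting material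
13 | triisopropylsilyl (E)-3-{3-methoxy-4-[(triisopropylsilyl)oxy]phenyl}acrylate | COc1cc(/C=C/C(=O)O[Si](C(C)C)(C(C)C)C(C)C)ccc1O[Si](C(C)C)(C(C)C)C(C)C | intermediate (not isolated)
14 | (E)-3-{3-methoxy-4-[(triisopropylsilyl)oxy]phenyl}acrylic acid | COc1cc(/C=C/C(=O)O)ccc1O[Si](C(C)C)(C(C)C)C(C)C | intermediate
15 | (2R,3R)-4-hydroxy-2,3-bis{3-methoxy-4-[(triisopropylsilyl)oxy]benzyl}butyl (E)-3-{3-methoxy-4-[(triisopropylsilyl)oxy]phenyl}acrylate | COc1cc(/C=C/C(=O)OC[C@H](Cc2ccc(O[Si](C(C)C)(C(C)C)C(C)C)c(OC)c2)[C@H](CO)Cc2ccc(O[Si](C(C)C)(C(C)C)C(C)C)c(OC)c2)ccc1O[Si](C(C)C)(C(C)C)C(C)C | intermediate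
16 | hanultarin | COc1cc(/C=C/C(=O)OC[C@H](Cc2ccc(O)c(OC)c2)[C@H](CO)Cc2ccc(O)c(OC)c2)ccc1O | target

## Step count and risks

Total step count: 10. Longest linear sequence: 8 steps (steps 1, 3, 4, 5, 6, 7, 9, 10).

Steps most likely to fail:

Step 5. C-alkylation of enolate 8, which is crowded by the fully substituted dithianyl carbon next to it, may be slower than proton transfer or retro-Michael release of 7, and the ionisable bromide 5 may self-condense before it is consumed. The fallback sets out from 3 and 6 and returns at 10; it separates the two bond formations so that the alkylation is done on an unhindered enolate. The conjugate addition is run as in step 5 but enolate 8 is quenched with aqueous NH4Cl, which should give (4R,5R)-4-(2-{3-methoxy-4-[(triisopropylsilyl)oxy]phenyl}-1,3-dithian-2-yl)-5-(l-menthyloxy)dihydrofuran-2(3H)-one F1. Raney Ni in EtOH should convert it into (4R,5R)-4-{3-methoxy-4-[(triisopropylsilyl)oxy]benzyl}-5-(l-menthyloxy)dihydrofuran-2(3H)-one F2. LiN(SiMe3)2 in THF at −78 °C then generates lithium (4R,5R)-4-{3-methoxy-4-[(triisopropylsilyl)oxy]benzyl}-5-(l-menthyloxy)-4,5-dihydrofuran-2-olate F3 (not isolated), which no longer can fragment and should be alkylated by 5 (DMPU) anti to the position-4 benzyl group, the standard trans-selective alkylation of β-benzyl-γ-butyrolactone enolates, to give 10.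

Step 9. Over-acylation: the second hydroxyl of the monoester may react at a rate similar to the first, so that the product distribution becomes statistical and material is lost to the diester. The fallback sets out from 11 and returns at 15; it replaces rate control by a ring that forces monofunctionalisation. Diol 11 with 4-methoxybenzaldehyde dimethyl acetal and PPTS in CH2Cl2 should close the seven-membered acetal (5R,6R)-2-(4-methoxyphenyl)-5,6-bis{3-methoxy-4-[(triisopropylsilyl)oxy]benzyl}-1,3-dioxepane F4, whose acetal carbon is not a stereocentre because of the twofold symmetry of the diol. Reductive opening with i-Bu2AlH in CH2Cl2 at 0 °C, where either C–O cleavage gives the same product, should give (2R,3R)-4-[(4-methoxybenzyl)oxy]-2,3-bis{3-methoxy-4-[(triisopropylsilyl)oxy]benzyl}butan-1-ol F5. Esterification of the single free hydroxyl with excess 14 (EDC·HCl, DMAP) should give (2R,3R)-4-[(4-methoxybenzyl)oxy]-2,3-bis{3-methoxy-4-[(triisopropylsilyl)oxy]benzyl}butyl (E)-3-{3-methoxy-4-[(triisopropylsilyl)oxy]phenyl}acrylate F6, and oxidative removal of the 4-methoxybenzyl ether with DDQ in CH2Cl2/pH 7 buffer at 0 °C should give 15.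

Step 6. Hydrogenolysis of the hindered, fully substituted dithioketal may stall at a thioether or vinyl sulfide stage, or residual alkali in the nickel may open or epimerise the pseudo-ester. The fallback sets out from 9 and returns at 10; it unmasks the carbonyl and removes the oxygen instead of the sulfur. Alkylative hydrolysis of the dithiane (MeI, CaCO3, MeCN/H2O, 40 °C) should give (3R,4R,5R)-3-{3-methoxy-4-[(triisopropylsilyl)oxy]benzyl}-4-{3-methoxy-4-[(triisopropylsilyl)oxy]benzoyl}-5-(l-menthyloxy)dihydrofuran-2(3H)-one F7. Hydrogenolysis of this electron-rich aryl ketone through the benzylic alcohol (H2, Pd/C, EtOAc/AcOH) should give 10; any epimerisation next to the ketone leads to the same, thermodynamically preferred all-trans lactone.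

Further compounds
F1 | step 5 | (4R,5R)-4-(2-{3-methoxy-4-[(triisopropylsilyl)oxy]phenyl}-1,3-dithian-2-yl)-5-(l-menthyloxy)dihydrofuran-2(3H)-one | O=C1C[C@@H](C2(c3ccc(O[Si](C(C)C)(C(C)C)C(C)C)c(OC)c3)SCCCS2)[C@H](O[C@@H]2C[C@H](C)CC[C@H]2C(C)C)O1
F2 | step 5 | (4R,5R)-4-{3-methoxy-4-[(triisopropylsilyl)oxy]benzyl}-5-(l-menthyloxy)dihydrofuran-2(3H)-one | O=C1C[C@@H](Cc2ccc(O[Si](C(C)C)(C(C)C)C(C)C)c(OC)c2)[C@H](O[C@@H]2C[C@H](C)CC[C@H]2C(C)C)O1
F3 | step 5 | lithium (4R,5R)-4-{3-methoxy-4-[(triisopropylsilyl)oxy]benzyl}-5-(l-menthyloxy)-4,5-dihydrofuran-2-olate | [Li]OC1=C[C@@H](Cc2ccc(O[Si](C(C)C)(C(C)C)C(C)C)c(OC)c2)[C@H](O[C@@H]2C[C@H](C)CC[C@H]2C(C)C)O1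
F4 | step 9 | (5R,6R)-2-(4-methoxyphenyl)-5,6-bis{3-methoxy-4-[(triisopropylsilyl)oxy]benzyl}-1,3-dioxepane | COc1ccc(C2OC[C@H](Cc3ccc(O[Si](C(C)C)(C(C)C)C(C)C)c(OC)c3)[C@H](CO2)Cc2ccc(O[Si](C(C)C)(C(C)C)C(C)C)c(OC)c2)cc1
F5 | step 9 | (2R,3R)-4-[(4-methoxybenzyl)oxy]-2,3-bis{3-methoxy-4-[(triisopropylsilyl)oxy]benzyl}butan-1-ol | COc1ccc(COC[C@H](Cc2ccc(O[Si](C(C)C)(C(C)C)C(C)C)c(OC)c2)[C@H](CO)Cc2ccc(O[Si](C(C)C)(C(C)C)C(C)C)c(OC)c2)cc1
F6 | step 9 | (2R,3R)-4-[(4-methoxybenzyl)oxy]-2,3-bis{3-methoxy-4-[(triisopropylsilyl)oxy]benzyl}butyl (E)-3-{3-methoxy-4-[(triisopropylsilyl)oxy]phenyl}acrylate | COc1ccc(COC[C@H](Cc2ccc(O[Si](C(C)C)(C(C)C)C(C)C)c(OC)c2)[C@H](COC(=O)/C=C/c2ccc(O[Si](C(C)C)(C(C)C)C(C)C)c(OC)c2)Cc2ccc(O[Si](C(C)C)(C(C)C)C(C)C)c(OC)c2)cc1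
F7 | step 6 | (3R,4R,5R)-3-{3-methoxy-4-[(triisopropylsilyl)oxy]benzyl}-4-{3-methoxy-4-[(triisopropylsilyl)oxy]benzoyl}-5-(l-menthyloxy)dihydrofuran-2(3H)-one | O=C1O[C@@H](O[C@@H]2C[C@H](C)CC[C@H]2C(C)C)[C@H](C(=O)c2ccc(O[Si](C(C)C)(C(C)C)C(C)C)c(OC)c2)[C@H]1Cc1ccc(O[Si](C(C)C)(C(C)C)C(C)C)c(OC)c1
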